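If you want the length of these chains, count how many monomer units a living end has added by 50 s.

    free monomer + initiator → living end + monomer in chains (k1 = 0.00535 /M/s)
    free monomer + living end → monomer in chains + living end, rate k2*[living end]*[free monomer] (k2 = 0.516 /M/s)
    free monomer + initiator → spent initiator (k3 = 0.0140 /M/s)

free monomer 1.2 M; initiator 3.4 mol%; time 50 s

- average number of monomer units in a chain (chains begun, living or dead) at 50 s
- part of the free monomer that has reacted at 50 s

- the average divides the monomer in chains by the number of chains begun, living and dead together
- run time (flask): 50 s

Here is the puzzle. At the charged [free monomer], a living end makes 0.619 /s additions, so 31.0 in 50 s. If each of the 0.0408 M of initiator carried such an end from the start, that would ask for 1.26 M of free monomer, more than the 1.2 M charged. Yet the chain-starting step by itself, the other concentrations held at their charge, gives free monomer a half-life of 53 min, long against the run.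

Clear it up by counting the ends as they come. With [free monomer] held at its charge, the starting and spending steps together consume initiator with a pseudo-first-order constant of 0.0232 /s, and 27.6% of what they consume begins a chain. That gives 0.00775 M of chains by 50 s. Averaged over this falling rate of starts, a chain has lived 29.7 s, which at the charged [free monomer] makes 18.4 turns per chain begun, the additions made by the average chain. With its first unit, I expect 19.4 units and 14.2% reacted.

The forecast gives 18.3 units and 13.1% reacted, on the ground that “Propagation on those slowly accumulating living ends dominates monomer use”. My length stands above it.

The flask gives 18.3 units and 13.1% reacted, with 33% of its initiator still there at 50.0 s. Now take the neighbour flask with 0.72 M of free monomer, at the same loading and time. For that neighbour flask, with [free monomer] again held at its charge, I reckon a fading constant of 0.0139 /s, an average chain age of 27.9 s and 10.4 turns, so 11.4 units. That neighbour flask reads 11.1 units.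

The constants used here were drawn at random within sensible limits.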